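**Retrosynthetic overview**
- The (10E) diene bond is cut last: Horner–Wadsworth–Emmons between a farnesal-type enal and a 4-(phosphonomethyl)butenolide, whose ring is made beforehand from dihydroxyacetone.
- The (3Z)-alkylidene lactone comes from the key union: intermolecular aldol of the (R)-γ-lactone lithium enolate with a C12 aldehyde, then stereospecific anti dehydration.
- The C12 aldehyde comes from (2E,6E)-farnesol (silyl ether) by terminal bromohydrin, epoxide and periodate cleavage; both E trisubstituted alkenes are bought in.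
- The (R)-lactone comes from D-glutamic acid (lactonisation with retention), then Wittig isopropylidenation.
- Ring order: the γ-butyrolactone ring first (step 1); the butenolide ring separately (step 13), attached in the last step.

Assumption: the SMILES is read as the (3Z,5R)-lactone with 4E,8E,10E side-chain alkenes; rt means room temperature.

**Step 1**
Reactants: 1 D-glutamic acid
Product: 3 (2R)-5-oxooxolane-2-carboxylic acid, via diazonium carboxylate 2 (not isolated)
Conditions: NaNO2, 2 M aq HCl, 0 °C → rt, 16 h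
Reagents that add atoms: none
Why: Diazotisation–lactonisation of an α-amino acid, in which carboxylate participation gives a double inversion and so net retention, keeping the centre R.

**Step 2**
Reactants: 3 (2R)-5-oxooxolane-2-carboxylic acid
Product: 4 (5R)-5-(hydroxymethyl)oxolan-2-one
Conditions: BH3·SMe2, THF, 0 °C → rt; MeOH quench
Reagents that add atoms: none
Why: Borane reduction is chemoselective for the carboxylic acid over the lactone and does not touch the stereocentre.

**Step 3**
Reactants: 4 (5R)-5-(hydroxymethyl)oxolan-2-one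
Product: 5 (2R)-5-oxooxolane-2-carbaldehyde
Conditions: Dess–Martin periodinane, CH2Cl2, 0 °C → rt; filter, use crude at once
Reagents that add atoms: none
Why: Dess–Martin oxidation under non-aqueous, non-basic conditions gives the water-soluble, epimerisable α-alkoxy aldehyde without loss of configuration.

**Step 4**
Reactants: 5 (2R)-5-oxooxolane-2-carbaldehyde; 6 isopropyl(triphenyl)phosphonium iodide
Product: 8 (5R)-5-(2-methylprop-1-en-1-yl)oxolan-2-one, via phosphorus ylide 7 (not isolated)
Conditions: 6, KN(SiMe3)2, THF, 0 °C; ylide added to 5, THF, −78 → 0 °C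
Reagents that add atoms: none
Why: Wittig olefination of the aldehyde by the non-stabilised ylide is much faster than attack on the lactone at −78 °C, and inverse addition limits α-epimerisation so the centre stays R.

**Step 5**
Reactants: 9 (2E,6E)-farnesol
Product: 10 tert-butyl(diphenyl){[(2E,6E)-3,7,11-trimethyldodeca-2,6,10-trien-1-yl]oxy}silane
Conditions: TBDPSCl, imidazole, DMF, rt
Reagents that add atoms: tert-butyl(chloro)diphenylsilane, CC(C)(C)[Si](Cl)(c1ccccc1)c1ccccc1
Why: Silylation of the primary allylic alcohol gives an acid- and base-robust ether that survives periodic acid, enolate and sulfurane chemistry.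

**Step 6**
Reactants: 10 tert-butyl(diphenyl){[(2E,6E)-3,7,11-trimethyldodeca-2,6,10-trien-1-yl]oxy}silane
Product: 11 (6E,10E)-3-bromo-12-{[tert-butyl(diphenyl)silyl]oxy}-2,6,10-trimethyldodeca-6,10-dien-2-ol (racemic at C3)
Conditions: NBS (1.1 equiv), THF/H2O (3:1), 0 °C
Reagents that add atoms: N-bromosuccinimide, O=C1CCC(=O)N1Br; water, O
Why: van Tamelen bromohydrin formation in aqueous medium selects the exposed terminal trisubstituted alkene and opens the bromonium ion at the tertiary carbon; the new centre is racemic and is cleaved away in step 8.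

**Step 7**
Reactants: 11 bromohydrin
Product: 12 tert-butyl{[(2E,6E)-9-(3,3-dimethyloxiran-2-yl)-3,7-dimethylnona-2,6-dien-1-yl]oxy}diphenylsilane (racemic)
Conditions: K2CO3, MeOH, rt
Reagents that add atoms: none
Why: Intramolecular Williamson closure of the bromohydrin gives the terminal epoxide cleanly.

**Step 8**
Reactants: 12 terminal epoxide
Product: 14 (4E,8E)-10-{[tert-butyl(diphenyl)silyl]oxy}-4,8-dimethyldeca-4,8-dienal, via diol 13 (not isolated)
Conditions: H5IO6, THF/Et2O, 0 °C
Reagents that add atoms: none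
Why: Periodic acid opens the epoxide to the glycol and cleaves it (Malaprade cleavage) to the aldehyde and acetone without touching the two E alkenes or the silyl ether.

**Step 9 (key union)**
Reactants: 8 (5R)-5-(2-methylprop-1-en-1-yl)oxolan-2-one; 14 (4E,8E)-10-{[tert-butyl(diphenyl)silyl]oxy}-4,8-dimethyldeca-4,8-dienal
Product: 16 (3R,5R)-3-[(1R,4E,8E)-10-{[tert-butyl(diphenyl)silyl]oxy}-1-hydroxy-4,8-dimethyldeca-4,8-dien-1-yl]-5-(2-methylprop-1-en-1-yl)oxolan-2-one, via lithium enolate 15 (not isolated)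
Conditions: LiN(i-Pr)2 (1.3 equiv), THF, −78 °C; then 14, −78 °C, 30 min; AcOH quench at −78 °C; chromatography to collect the anti adducts
Reagents that add atoms: none
Why: Intermolecular aldol addition in which the ring-locked E(O) lactone enolate reacts through a Zimmerman–Traxler chair to give the anti C3/C1' adduct, the aldehyde entering trans to the C5 substituent; C3 is erased in step 10, so the anti 3-epimer is carried along as well.

**Step 10**
Reactants: 16 anti aldol adduct
Product: 18 (3Z,5R)-3-[(4E,8E)-10-{[tert-butyl(diphenyl)silyl]oxy}-4,8-dimethyldeca-4,8-dien-1-ylidene]-5-(2-methylprop-1-en-1-yl)oxolan-2-one, via alkoxysulfurane 17 (not isolated)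
Conditions: Martin sulfurane Ph2S[OC(CF3)2Ph]2 (1.5 equiv), CH2Cl2, 0 °C → rt; chromatography removes any 3E isomer
Reagents that add atoms: none
Why: Martin sulfurane dehydration is an anti-periplanar E2 elimination with the weakly basic fluoroalkoxide, which from the anti aldol places the chain cis to the lactone carbonyl and so gives the 3Z alkene.

**Step 11**
Reactants: 18 silyl ether
Product: 19 (3Z,5R)-3-[(4E,8E)-10-hydroxy-4,8-dimethyldeca-4,8-dien-1-ylidene]-5-(2-methylprop-1-en-1-yl)oxolan-2-one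
Conditions: Bu4NF, AcOH (1:1), THF, 0 °C → rt
Reagents that add atoms: none
Why: Acetic acid-buffered fluoride desilylation is near neutral, so the Z-alkylidene lactone and the allylic lactone C–O bond are not isomerised or opened.

**Step 12**
Reactants: 19 allylic alcohol
Product: 20 (2E,6E,10Z)-3,7-dimethyl-10-[(5R)-5-(2-methylprop-1-en-1-yl)-2-oxooxolan-3-ylidene]deca-2,6-dienal
Conditions: MnO2, CH2Cl2, rt
Reagents that add atoms: none
Why: MnO2 oxidises only the primary allylic alcohol to the enal under neutral conditions with retention of the 2E geometry.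

**Step 13**
Reactants: 21 1,3-dihydroxyacetone (used as its commercial dimer); 22 ethyl (triphenylphosphoranylidene)acetate
Product: 24 4-(hydroxymethyl)furan-2(5H)-one, via hydroxy ester 23 (not isolated)
Conditions: CH2Cl2, rt, 16 h
Reagents that add atoms: none
Why: Wittig olefination of the activated α-hydroxy ketone gives an enoate that always has one hydroxymethyl group cis to the ester and lactonises spontaneously to the butenolide.

**Step 14**
Reactants: 24 4-(hydroxymethyl)furan-2(5H)-one
Product: 25 4-(bromomethyl)furan-2(5H)-one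
Conditions: CBr4, PPh3, CH2Cl2, 0 °C
Reagents that add atoms: tetrabromomethane, BrC(Br)(Br)Br
Why: Appel bromination converts the primary allylic alcohol to the bromide under neutral conditions that spare the butenolide.

**Step 15**
Reactants: 25 4-(bromomethyl)furan-2(5H)-one
Product: 26 diethyl [(5-oxo-2,5-dihydrofuran-3-yl)methyl]phosphonate
Conditions: P(OEt)3, toluene, 100 °C
Reagents that add atoms: triethyl phosphite, CCOP(OCC)OCC
Why: Michaelis–Arbuzov reaction of the reactive allylic bromide gives the vinylogous phosphonoacetate-type reagent.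

**Step 16**
Reactants: 20 enal; 26 diethyl [(5-oxo-2,5-dihydrofuran-3-yl)methyl]phosphonate
Product: 28 (3Z,5R)-3-[(4E,8E,10E)-4,8-dimethyl-11-(5-oxo-2,5-dihydrofuran-3-yl)undeca-4,8,10-trien-1-ylidene]-5-(2-methylprop-1-en-1-yl)oxolan-2-one, via lithiated phosphonate 27 (not isolated)
Conditions: 26 (1.3 equiv), LiN(SiMe3)2 (1.2 equiv), THF, −78 °C; then 20, −78 → 0 °C
Reagents that add atoms: none
Why: Horner–Wadsworth–Emmons olefination of the enal by the ester-stabilised vinylogous phosphonate anion reacts at the carbon next to phosphorus and gives the E alkene; the weakly basic anion leaves the Z-alkylidene lactone and the C5 centre alone.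

**Compound list**
1 | D-glutamic acid | N[C@H](CCC(=O)O)C(=O)O | starting material
2 | (R)-diazonium carboxylate of 1 | [O-]C(=O)[C@@H](CCC(O)=O)[N+]#N | intermediate (not isolated)
3 | (2R)-5-oxooxolane-2-carboxylic acid | OC(=O)[C@H]1CCC(=O)O1 | intermediate
4 | (5R)-5-(hydroxymethyl)oxolan-2-one | OC[C@H]1CCC(=O)O1 | intermediate
5 | (2R)-5-oxooxolane-2-carbaldehyde | O=C[C@H]1CCC(=O)O1 | intermediate
6 | isopropyl(triphenyl)phosphonium iodide | CC(C)[P+](c1ccccc1)(c1ccccc1)c1ccccc1.[I-] | starting material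
7 | isopropylidene(triphenyl)phosphorane | CC(C)=P(c1ccccc1)(c1ccccc1)c1ccccc1 | intermediate (not isolated)
8 | (5R)-5-(2-methylprop-1-en-1-yl)oxolan-2-one | CC(C)=C[C@H]1CCC(=O)O1 | intermediate
9 | (2E,6E)-farnesol | CC(C)=CCC/C(C)=C/CC/C(C)=C/CO | starting material
10 | tert-butyl(diphenyl){[(2E,6E)-3,7,11-trimethyldodeca-2,6,10-trien-1-yl]oxy}silane | CC(C)=CCC/C(C)=C/CC/C(C)=C/CO[Si](c1ccccc1)(c1ccccc1)C(C)(C)C | intermediate
11 | (6E,10E)-3-bromo-12-{[tert-butyl(diphenyl)silyl]oxy}-2,6,10-trimethyldodeca-6,10-dien-2-ol (racemic) | CC(C)(O)C(Br)CC/C(C)=C/CC/C(C)=C/CO[Si](c1ccccc1)(c1ccccc1)C(C)(C)C | intermediate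
12 | tert-butyl{[(2E,6E)-9-(3,3-dimethyloxiran-2-yl)-3,7-dimethylnona-2,6-dien-1-yl]oxy}diphenylsilane (racemic) | CC1(C)OC1CC/C(C)=C/CC/C(C)=C/CO[Si](c1ccccc1)(c1ccccc1)C(C)(C)C | intermediate
13 | (6E,10E)-12-{[tert-butyl(diphenyl)silyl]oxy}-2,6,10-trimethyldodeca-6,10-diene-2,3-diol (racemic) | CC(C)(O)C(O)CC/C(C)=C/CC/C(C)=C/CO[Si](c1ccccc1)(c1ccccc1)C(C)(C)C | intermediate (not isolated)
14 | (4E,8E)-10-{[tert-butyl(diphenyl)silyl]oxy}-4,8-dimethyldeca-4,8-dienal | O=CCC/C(C)=C/CC/C(C)=C/CO[Si](c1ccccc1)(c1ccccc1)C(C)(C)C | intermediate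
15 | lithium (5R)-5-(2-methylprop-1-en-1-yl)-4,5-dihydrofuran-2-olate | CC(C)=C[C@H]1CC=C([O-])O1.[Li+] | intermediate (not isolated)
16 | (3R,5R)-3-[(1R,4E,8E)-10-{[tert-butyl(diphenyl)silyl]oxy}-1-hydroxy-4,8-dimethyldeca-4,8-dien-1-yl]-5-(2-methylprop-1-en-1-yl)oxolan-2-one (major anti adduct; the anti (3S,1'S) epimer is carried along) | CC(C)=C[C@H]1C[C@H]([C@H](O)CC/C(C)=C/CC/C(C)=C/CO[Si](c2ccccc2)(c2ccccc2)C(C)(C)C)C(=O)O1 | intermediate
17 | mixed alkoxysulfurane of 16 (O-bound Ph2S[OC(CF3)2Ph] group at C1') | CC(C)=C[C@H]1C[C@H]([C@H](OS(c2ccccc2)(c2ccccc2)OC(c2ccccc2)(C(F)(F)F)C(F)(F)F)CC/C(C)=C/CC/C(C)=C/CO[Si](c2ccccc2)(c2ccccc2)C(C)(C)C)C(=O)O1 | intermediate (not isolated)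
18 | (3Z,5R)-3-[(4E,8E)-10-{[tert-butyl(diphenyl)silyl]oxy}-4,8-dimethyldeca-4,8-dien-1-ylidene]-5-(2-methylprop-1-en-1-yl)oxolan-2-one | CC(C)=C[C@H]1C/C(=C/CC/C(C)=C/CC/C(C)=C/CO[Si](c2ccccc2)(c2ccccc2)C(C)(C)C)C(=O)O1 | intermediate
19 | (3Z,5R)-3-[(4E,8E)-10-hydroxy-4,8-dimethyldeca-4,8-dien-1-ylidene]-5-(2-methylprop-1-en-1-yl)oxolan-2-one | CC(C)=C[C@H]1C/C(=C/CC/C(C)=C/CC/C(C)=C/CO)C(=O)O1 | intermediate
20 | (2E,6E,10Z)-3,7-dimethyl-10-[(5R)-5-(2-methylprop-1-en-1-yl)-2-oxooxolan-3-ylidene]deca-2,6-dienal | CC(C)=C[C@H]1C/C(=C/CC/C(C)=C/CC/C(C)=C/C=O)C(=O)O1 | intermediate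
21 | 1,3-dihydroxyacetone | OCC(=O)CO | starting material
22 | ethyl (triphenylphosphoranylidene)acetate | CCOC(=O)C=P(c1ccccc1)(c1ccccc1)c1ccccc1 | starting material
23 | ethyl 4-hydroxy-3-(hydroxymethyl)but-2-enoate | CCOC(=O)C=C(CO)CO | intermediate (not isolated)
24 | 4-(hydroxymethyl)furan-2(5H)-one | OCC1=CC(=O)OC1 | intermediate
25 | 4-(bromomethyl)furan-2(5H)-one | BrCC1=CC(=O)OC1 | intermediate
26 | diethyl [(5-oxo-2,5-dihydrofuran-3-yl)methyl]phosphonate | CCOP(=O)(CC1=CC(=O)OC1)OCC | intermediate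
27 | lithium salt of the carbanion of 26 (at the carbon next to phosphorus) | CCOP(=O)([CH-]C1=CC(=O)OC1)OCC.[Li+] | intermediate (not isolated)
28 | (3Z,5R)-3-[(4E,8E,10E)-4,8-dimethyl-11-(5-oxo-2,5-dihydrofuran-3-yl)undeca-4,8,10-trien-1-ylidene]-5-(2-methylprop-1-en-1-yl)oxolan-2-one | CC(C)=C[C@H]1C/C(=C/CC/C(C)=C/CC/C(C)=C/C=C/C2=CC(=O)OC2)C(=O)O1 | target

**Totals**
Total step count: 16. Longest linear sequence: 9 steps (steps 1–4, 9–12, 16; the farnesol branch, steps 5–8, 9–12, 16, is equally long).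

**Three steps most likely to fail**

Step 9 (aldol). Lithium lactone enolates often give only modest anti:syn ratios with unbranched aldehydes, and the aldehyde can enolise. Syn adducts that slip through would give the 3E alkene in step 10 and must be separated. The fallback sets out from 8 and comes back at 18, skipping 16 and step 10. Lactone 8 is deprotonated with LiN(i-Pr)2 and O-phosphorylated with bis(2,2,2-trifluoroethyl) phosphorochloridate to the enol phosphate (5R)-5-(2-methylprop-1-en-1-yl)-4,5-dihydrofuran-2-yl bis(2,2,2-trifluoroethyl) phosphate F1. A second equivalent of LiN(i-Pr)2 rearranges it by a 1,3 oxygen-to-carbon phosphoryl shift to the phosphono lactone (5R)-3-[bis(2,2,2-trifluoroethoxy)phosphoryl]-5-(2-methylprop-1-en-1-yl)oxolan-2-one F2. F2 with KN(SiMe3)2/18-crown-6 and aldehyde 14 in THF at −78 °C, a Still–Gennari-type Horner–Wadsworth–Emmons olefination under kinetic control, is expected to give the Z-alkylidene lactone 18 directly.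

Step 10 (dehydration). If the elimination leaks through an enolate (E1cB), the thermodynamically preferred 3E isomer forms. The fallback sets out from 16, used as any mixture of diastereomers, and comes back at 18. Dess–Martin oxidation gives the β-keto lactone (5R)-3-[(4E,8E)-10-{[tert-butyl(diphenyl)silyl]oxy}-4,8-dimethyldeca-4,8-dienoyl]-5-(2-methylprop-1-en-1-yl)oxolan-2-one F3. Its potassium enolate is O-triflated under non-chelating conditions (KN(SiMe3)2, 18-crown-6, PhNTf2, THF, −78 °C), where the two oxygens turn away from each other. This gives the enol triflate (3E,5R)-3-[(4E,8E)-10-{[tert-butyl(diphenyl)silyl]oxy}-4,8-dimethyl-1-(trifluoromethanesulfonyloxy)deca-4,8-dien-1-ylidene]-5-(2-methylprop-1-en-1-yl)oxolan-2-one F4, with the chain cis to the lactone carbonyl. Reduction with HCO2H/Bu3N catalysed by Pd(OAc)2/PPh3 (DMF, 60 °C) replaces the triflate by hydrogen with retention and gives 18.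

Step 16 (final olefination). The vinylogous phosphonate anion may give E/Z mixtures at the new alkene, or the base may isomerise the enal or the alkylidene lactone. The fallback sets out from 20 and comes back at 28. Takai iodo-olefination (CrCl2, CHI3, THF, 0 °C) gives the E-dienyl iodide (3Z,5R)-3-[(4E,8E,10E)-11-iodo-4,8-dimethylundeca-4,8,10-trien-1-ylidene]-5-(2-methylprop-1-en-1-yl)oxolan-2-one F5. Stille coupling of F5 with the known stannane 4-(tributylstannyl)furan-2(5H)-one (Pd2(dba)3, AsPh3, CuI, DMF, rt) attaches the preformed butenolide with retention of alkene geometry and gives 28 without any basic step.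

**Further compounds**
F1 | step 9 | (5R)-5-(2-methylprop-1-en-1-yl)-4,5-dihydrofuran-2-yl bis(2,2,2-trifluoroethyl) phosphate | CC(C)=C[C@H]1CC=C(OP(=O)(OCC(F)(F)F)OCC(F)(F)F)O1
F2 | step 9 | (5R)-3-[bis(2,2,2-trifluoroethoxy)phosphoryl]-5-(2-methylprop-1-en-1-yl)oxolan-2-one (C3 epimers) | CC(C)=C[C@H]1CC(P(=O)(OCC(F)(F)F)OCC(F)(F)F)C(=O)O1
F3 | step 10 | (5R)-3-[(4E,8E)-10-{[tert-butyl(diphenyl)silyl]oxy}-4,8-dimethyldeca-4,8-dienoyl]-5-(2-methylprop-1-en-1-yl)oxolan-2-one (C3 epimers) | CC(C)=C[C@H]1CC(C(=O)CC/C(C)=C/CC/C(C)=C/CO[Si](c2ccccc2)(c2ccccc2)C(C)(C)C)C(=O)O1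
F4 | step 10 | (3E,5R)-3-[(4E,8E)-10-{[tert-butyl(diphenyl)silyl]oxy}-4,8-dimethyl-1-(trifluoromethanesulfonyloxy)deca-4,8-dien-1-ylidene]-5-(2-methylprop-1-en-1-yl)oxolan-2-one | CC(C)=C[C@H]1C/C(=C(/CC/C(C)=C/CC/C(C)=C/CO[Si](c2ccccc2)(c2ccccc2)C(C)(C)C)OS(=O)(=O)C(F)(F)F)C(=O)O1
F5 | step 16 | (3Z,5R)-3-[(4E,8E,10E)-11-iodo-4,8-dimethylundeca-4,8,10-trien-1-ylidene]-5-(2-methylprop-1-en-1-yl)oxolan-2-one | CC(C)=C[C@H]1C/C(=C/CC/C(C)=C/CC/C(C)=C/C=C/I)C(=O)O1
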